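The earlier runs and the new flask come from a simulation with made-up constants; the scatter is artificial.

**Allowance first.** Against the J of the north-west flask the D charged stands at 5.00 to one, against the J of the south flask at 0.938 to one. Call this ratio, the exchanges D can pay per J charged, the allowance: each step from J to G, G to E and E to X takes one D and gives one Z.

| flask | J | D | Z | remark | time |
|---|---|---|---|---|---|
| Tuesday's | 0.037 M | 0.075 M | 0.10 M | run made earlier |  |
| Wednesday's | 0.077 M | 0.075 M | 0.10 M | run made earlier |  |
| north-west | 0.015 M | 0.0750 M | 0.100 M |  | 25 min |
| south-east | 0.020 M | 0.0750 M | 0.100 M |  | 25 min |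
| west | 0.030 M | 0.0750 M | 0.100 M |  | 25 min |
| north-east | 0.050 M | 0.0750 M | 0.100 M |  | 25 min |
| south | 0.080 M | 0.0750 M | 0.100 M |  | 25 min |

| run | time / min | E / % |
|---|---|---|
| Tuesday's | 4.00 | 10.6 |
| Tuesday's | 8.00 | 21.5 |
| Tuesday's | 10.0 | 26.3 |
| Tuesday's | 15.0 | 29.7 |
| Tuesday's | 20.0 | 31.4 |
| Wednesday's | 1.33 | 0.9 |
| Wednesday's | 2.50 | 4.2 |
| Wednesday's | 5.00 | 10.8 |
| Wednesday's | 10.0 | 20.4 |
| Wednesday's | 20.0 | 26.8 |

(readings scatter by 0.5 percentage points)

* [E] (only what is free in solution) at the end for north-west, south-east, west, north-east, south, in this order
* the course of these numbers from the first flask to the last (falls, then rises / falls all the way / rises, then falls / hardly changes / rises all the way)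

- in percentages every species weighs as the J in it: one Q counts as two
- for E the Q are counted in
- the analysis behind the earlier runs scatters by 0.5 percentage points, standard deviation
- candidate steps: E + D -> Z + X; G + D -> Z + E; J + E <-> Q; J + D -> Z + G
- in an amount of E, one Q counts as one E
- the concentration of E that is asked is that of its free form alone
- "hardly changes" means that all values lie within two and a half points (for a concentration: within two and a half percent of the largest)

**First estimate.** E costs two exchanges, so an allowance of two is the crossing. It lies at a J charge of 0.0375 M, above the west flask and below the north-east flask. Above that charge D becomes the limiting reagent for E, so you would expect the row to bend there.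

**First objection.** That counts a finished flask, and these flasks are not finished. In Wednesday's run the allowance of 0.974 would pay for E up to 48.7 % of the charge, yet the reading at 20.0 min is lower, 26.8 %. Tuesday's run, with an allowance of 2.03, reads 31.4 % at that time. From Tuesday to Wednesday the charge of J grew by a factor of 2.08, and the amount of E with Q counted, as read at that time, by 1.78. So at that time Wednesday's run, above the crossing, holds more E with Q counted than Tuesday's, and you should look for the bend at a higher charge than the crossing.

**Second objection.** Those readings include Q, but you are asked for free E. Each Q holds one E on a J, and a shrinking allowance should leave a larger fraction of J unexchanged, so free E should turn before E with Q counted does. The runs do not separate the two forms, so this reckoning commits to a shape and a place, not to concentrations: the row rises past 0.0375 M, and the south flask stands below the top.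

**The forecast.** It reads 0.0024 M, 0.0027 M, 0.003 M, 0.0032 M, 0.0031 M, course rises, then falls, and adds: “K is poorly fixed, so the ranges are wide”.

**The result.** The flasks give 0.00236 M, 0.00338 M, 0.00526 M, 0.00728 M, 0.00581 M, course rises, then falls. The row turns at a J charge of 0.054 M, an allowance of 1.38, above the crossing.

    E + D → Z + X (k = 0.0520 L mol⁻¹ s⁻¹)
    G + D → Z + E (k = 0.0480 L mol⁻¹ s⁻¹)
    J + E ⇌ Q, settled at all times (K = 130 L mol⁻¹)
    J + D → Z + G (k = 0.0290 L mol⁻¹ s⁻¹)

**Two ends.** In the north-west flask the half-life of free E by E + D alone, other concentrations as charged, is 3.0 min, shorter than the run of 25 min, and D has paid 2.17 exchanges per J out of an allowance of 5.00, with X at 56.0 % of the J charged. In the south flask D has paid 0.893 exchanges per J out of an allowance of 0.938, with 4.8 % of its charge left, and X stands at 4.05 % of the J charged.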